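The chromanone is traced back to a benzofuran-3-one. Its spiro carbon C3, shared by the pyranone ring and the cyclobutene ring, carries both the aroyl carbon C4 and the O1-bound C2, the imprint of an acyl group that has moved from furanone C2 to an exocyclic carbon. The key step is a Lewis-acid 1,2-acyl shift in a spiro-epoxide: in one operation it forms C3–C4, enlarges the furanone to the pyranone and sets the quaternary stereocentre by inversion. The precursor is the (R,R)-oxirane of a Z-configured 2-(benzocyclobutenylidene)-4,6-dimethoxybenzofuran-3-one, reached by aryne [2+2], Knoevenagel condensation and asymmetric nucleophilic epoxidation; lactone reduction and Mitsunobu closure of O1–C2 complete the route.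

Key step: step 4

Atom labels: chromanone O1, C2, C3 (spiro), C4; benzocyclobutene aryl carbons C1'–C6' (OMe on C4' and C5'), four-ring carbon C7' (bound to C6', becomes chromanone C3) and C8' (CH2); before the key step the furanone atoms are O1, C2, C3.

Assumption: the sense of induction of the cinchona phase-transfer catalyst on this tetrasubstituted enone cannot be predicted with confidence; the cinchonidinium salt is written in step 3, and its pseudoenantiomeric cinchoninium salt would replace it if the (S) configuration at C7' were favoured.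

Step 1
Reactants: 1 1-bromo-2,3-dimethoxybenzene; 2 1,1-diethoxyethene
Product: 5 4,5-dimethoxybicyclo[4.2.0]octa-1,3,5-trien-7-one, via 3,4-dimethoxybenzyne 3 (not isolated), via diethyl acetal 4 (not isolated)
Conditions: NaNH2 (2.5 equiv), 2 (2 equiv), THF, reflux; then 1 M HCl, THF, rt
Reagents that add atoms: water, O
Why: Aryne–ketene acetal [2+2] cycloaddition followed by acetal hydrolysis: NaNH2 can remove HBr only towards C6, and in the resulting aryne 3 the nucleophilic CH2 terminus of 2 should attack the carbon remote from the neighbouring OMe so that the aryl anion formed next to OMe closes on the dialkoxycarbenium carbon, which places the future carbonyl on the ring carbon ortho to OMe as the target requires.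

Step 2
Reactants: 5 4,5-dimethoxybicyclo[4.2.0]octa-1,3,5-trien-7-one; 6 4,6-dimethoxybenzofuran-3(2H)-one
Product: 8 (Z)-2-(4,5-dimethoxybicyclo[4.2.0]octa-1,3,5-trien-7-ylidene)-4,6-dimethoxybenzofuran-3(2H)-one, via aldol adduct 7 (not isolated)
Conditions: TiCl4 (2 equiv), pyridine (4 equiv), THF, 0 °C to rt
Reagents that add atoms: none
Why: Knoevenagel-type aldol condensation under TiCl4/pyridine: the titanium enolate of the acidic C2 methylene of 6 adds to the strain-activated ketone and the aldolate 7 eliminates, and the push–pull alkene should equilibrate through reversible conjugate addition to the Z isomer, in which the furanone carbonyl lies next to the cyclobutene CH2 and away from the 5'-OMe.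

Step 3
Reactants: 8 (Z)-2-(4,5-dimethoxybicyclo[4.2.0]octa-1,3,5-trien-7-ylidene)-4,6-dimethoxybenzofuran-3(2H)-one
Product: 10 (2R,3'R)-4,4'',5'',6-tetramethoxy-3H-dispiro[benzofuran-2,2'-oxirane-3',7''-bicyclo[4.2.0]octa[1,3,5]trien]-3-one, via peroxy enolate 9 (not isolated)
Conditions: cumene hydroperoxide (1.5 equiv), N-(9-anthracenylmethyl)-O-benzylcinchonidinium bromide (10 mol %), 1 M aq KOH, toluene, 0 °C
Reagents that add atoms: cumene hydroperoxide, CC(C)(OO)c1ccccc1
Why: Weitz–Scheffer epoxidation under chiral phase-transfer catalysis: the cumyl peroxide anion, ion-paired with the cinchona cation, adds to the β-carbon C7' (helped by relief of ring strain as this carbon becomes tetrahedral) and thereby fixes its (R) configuration, and enolate 9 then closes the oxirane at C2 with loss of cumyl oxide; C8' cannot be deprotonated to a dienolate because that would create a benzocyclobutadiene.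

Step 4
Reactants: 10 (2R,3'R)-4,4'',5'',6-tetramethoxy-3H-dispiro[benzofuran-2,2'-oxirane-3',7''-bicyclo[4.2.0]octa[1,3,5]trien]-3-one
Product: 11 (R)-4,5,5',7'-tetramethoxyspiro[bicyclo[4.2.0]octa-1,3,5-triene-7,3'-chromane]-2',4'-dione
Conditions: BF3·OEt2 (1.1 equiv), CH2Cl2, −78 to −30 °C
Reagents that add atoms: none
Why: BF3 binds the oxirane oxygen and the C7'–O bond stretches at the benzylic carbon, supported by the ortho 5'-OMe; as it does so the aroyl carbon (furanone C3) shifts from C2 to C7' on the face opposite the departing oxygen, while C2, pushed by O1 and the borylated oxygen, becomes the lactone carbonyl. The closest known reaction is the Lewis-acid 1,2-acyl shift of α,β-epoxy ketones to 1,3-dicarbonyls (a Meinwald-type semipinacol rearrangement), the process that enlarges aurone epoxides to 3-substituted chromane-2,4-diones. The pyranone ring is closed by ring enlargement and not by cyclisation: C7' is inserted between C2 and the aroyl carbon as the new C3–C4 bond (chromane numbering) forms and the old furanone C2–C3 bond breaks. The spiro centre is set by stereospecific inversion at C7', so its (R) configuration follows from the (R) oxirane carbon made in step 3 alone, and a C2-epimeric oxirane with the same C7' configuration would converge on the same product. The step needs C–O cleavage at C7' and not at C2, which should be secured because a cation at C2 would sit next to the ketone carbonyl whereas C7' is benzylic, and it needs the shift to outrun opening or enlargement of the strained ring, which the doubly oxygenated, acetal-like migration origin C2 should ensure. The product has no hydrogen on C3, so the centre cannot epimerise afterwards.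

Step 5
Reactants: 11 (R)-4,5,5',7'-tetramethoxyspiro[bicyclo[4.2.0]octa-1,3,5-triene-7,3'-chromane]-2',4'-dione
Product: 13 (S)-(2-hydroxy-4,6-dimethoxyphenyl)[7-(hydroxymethyl)-4,5-dimethoxybicyclo[4.2.0]octa-1,3,5-trien-7-yl]methanone, via keto aldehyde 12 (not isolated)
Conditions: LiBH4 (2.5 equiv), THF, −20 to 0 °C; aq NH4Cl
Reagents that add atoms: none
Why: Borohydride reduction of an activated aryl ester: the lactone carbonyl is far more electrophilic than the C4 ketone, which is deactivated by the 5- and 7-methoxy groups and shielded by the quaternary carbon and is deactivated further once the lactone has opened to the ortho phenoxide, so aldehyde 12 and then alcohol 13 should form with the ketone and the non-enolisable spiro centre untouched.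

Step 6
Reactants: 13 (S)-(2-hydroxy-4,6-dimethoxyphenyl)[7-(hydroxymethyl)-4,5-dimethoxybicyclo[4.2.0]octa-1,3,5-trien-7-yl]methanone
Product: 14 (S)-4,5,5',7'-tetramethoxyspiro[bicyclo[4.2.0]octa-1,3,5-triene-7,3'-chroman]-4'-one
Conditions: PPh3, DIAD, THF, 0 °C to rt
Reagents that add atoms: none
Why: Intramolecular Mitsunobu etherification: the hydrogen-bonded phenol is acidic enough to protonate the betaine and displaces the primary alkoxyphosphonium in a 6-exo-tet SN2 closure, which is viable at this quaternary-flanked carbon because the spiro four-membered ring ties back two of its substituents and no β-hydrogen allows elimination; the stereocentre is a spectator.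

Compound list
1 | 1-bromo-2,3-dimethoxybenzene | COc1cccc(Br)c1OC | starting material
2 | 1,1-diethoxyethene | C=C(OCC)OCC | starting material
3 | 3,4-dimethoxybenzyne (1,2-didehydro-3,4-dimethoxybenzene; aryne bond between the former C–Br carbon and C6) | COC1=C(OC)C#CC=C1 | intermediate
4 | 7,7-diethoxy-4,5-dimethoxybicyclo[4.2.0]octa-1,3,5-triene (acetal carbon on the ring carbon ortho to OMe) | CCOC1(OCC)Cc2ccc(OC)c(OC)c21 | intermediate
5 | 4,5-dimethoxybicyclo[4.2.0]octa-1,3,5-trien-7-one (carbonyl on the ring carbon ortho to the 5-OMe) | COc1ccc2CC(=O)c2c1OC | intermediate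
6 | 4,6-dimethoxybenzofuran-3(2H)-one | COc1cc(OC)c2c(c1)OCC2=O | starting material
7 | 2-(7-hydroxy-4,5-dimethoxybicyclo[4.2.0]octa-1,3,5-trien-7-yl)-4,6-dimethoxybenzofuran-3(2H)-one (aldol adduct, held as its titanium alkoxide, mixture of diastereomers) | COc1cc(OC)c2c(c1)OC(C2=O)C1(O)Cc3ccc(OC)c(OC)c31 | intermediate
8 | (Z)-2-(4,5-dimethoxybicyclo[4.2.0]octa-1,3,5-trien-7-ylidene)-4,6-dimethoxybenzofuran-3(2H)-one (aryl carbon C6' cis to O1, CH2 cis to C3=O) | COc1cc(OC)c2c(c1)O/C(C2=O)=C1/Cc3ccc(OC)c(OC)c31 | intermediate
9 | potassium 2-[(7R)-4,5-dimethoxy-7-(2-phenylpropan-2-ylperoxy)bicyclo[4.2.0]octa-1,3,5-trien-7-yl]-4,6-dimethoxybenzofuran-3-olate (peroxy enolate; paired with the catalyst cation in the organic phase) | COc1cc(OC)c2c(c1)OC(=C2[O-])[C@@]1(OOC(C)(C)c3ccccc3)Cc3ccc(OC)c(OC)c31.[K+] | intermediate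
10 | (2R,3'R)-4,4'',5'',6-tetramethoxy-3H-dispiro[benzofuran-2,2'-oxirane-3',7''-bicyclo[4.2.0]octa[1,3,5]trien]-3-one (spiro-epoxide; aryl carbon cis to O1; R at furanone C2 and R at C7') | COc1cc(OC)c2c(c1)O[C@]3(C2=O)O[C@@]34Cc5ccc(OC)c(OC)c54 | intermediate
11 | (R)-4,5,5',7'-tetramethoxyspiro[bicyclo[4.2.0]octa-1,3,5-triene-7,3'-chromane]-2',4'-dione | COc1cc(OC)c2c(c1)OC(=O)[C@@]1(Cc3ccc(OC)c(OC)c31)C2=O | intermediate
12 | (S)-7-(2-hydroxy-4,6-dimethoxybenzoyl)-4,5-dimethoxybicyclo[4.2.0]octa-1,3,5-triene-7-carbaldehyde | COc1cc(OC)c(c(O)c1)C(=O)[C@@]1(C=O)Cc2ccc(OC)c(OC)c21 | intermediate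
13 | (S)-(2-hydroxy-4,6-dimethoxyphenyl)[7-(hydroxymethyl)-4,5-dimethoxybicyclo[4.2.0]octa-1,3,5-trien-7-yl]methanone | COc1cc(OC)c(c(O)c1)C(=O)[C@@]1(CO)Cc2ccc(OC)c(OC)c21 | intermediate
14 | (S)-4,5,5',7'-tetramethoxyspiro[bicyclo[4.2.0]octa-1,3,5-triene-7,3'-chroman]-4'-one (CNP0192565.1) | COc1cc(OC)c2c(c1)OC[C@@]1(Cc3ccc(OC)c(OC)c31)C2=O | target

Total step count: 6
Longest linear sequence: 6 steps (1 → 5 → 8 → 10 → 11 → 13 → 14)

Steps most likely to fail

1. Step 4. The oxirane may ionise at the acetal-type carbon C2 instead of C7', the four-membered ring may enlarge or open at the cationic stage, or fluoride may be captured, each outrunning the acyl shift. Fallback (sets out from ketone 5, comes back at target 14): the quaternary centre would be built by enolate chemistry and the pyranone closed by acylation of the arene.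
   - van Leusen reductive cyanation of 5 (TosMIC, KOt-Bu, DME/EtOH) would give 4,5-dimethoxybicyclo[4.2.0]octa-1,3,5-triene-7-carbonitrile F1.
   - Deprotonation with lithium diisopropylamide (THF, −78 °C) and aldol addition to monomeric formaldehyde would give racemic 7-(hydroxymethyl)-4,5-dimethoxybicyclo[4.2.0]octa-1,3,5-triene-7-carbonitrile F2.
   - Mitsunobu etherification with 3,5-dimethoxyphenol (PPh3, DIAD, toluene, 80 °C) would give 7-[(3,5-dimethoxyphenoxy)methyl]-4,5-dimethoxybicyclo[4.2.0]octa-1,3,5-triene-7-carbonitrile F3.
   - Intramolecular Houben–Hoesch acylation (TfOH, CH2Cl2, 0 °C; then water) would close the ketone onto either of the two equivalent ortho positions of the phenoxy ring and give racemic 14.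
   - Preparative HPLC on a chiral stationary phase would then separate 14 from the (R)-enantiomer of 14 F4.

2. Step 3. Facial discrimination at the hindered tetrasubstituted β-carbon may be poor, or conjugate addition to the electron-rich enone may be so slow that hydroxide-induced retro-aldol cleavage competes. Fallback (sets out from alkene 8, comes back at epoxide 10): asymmetric catalysis would be replaced by resolution. Racemic Weitz–Scheffer epoxidation (H2O2, NaOH, MeOH/CH2Cl2, 0 °C) would give racemic 10. Preparative HPLC on a polysaccharide chiral stationary phase would separate 10 from the (2S,3'S)-enantiomer of 10 F5 before the rearrangement.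

3. Step 2. Chloride- or base-induced opening of the strained ketone and self-condensation of the furanone may outrun the cross-condensation, or dehydration of the aldolate may stall. Fallback (sets out from acetal 4, isolated by omitting the acid treatment in step 1, and from furanone 6; comes back at alkene 8): the condensation would be split into an acetal addition and a separate elimination.
   - Silylation of 6 (TBSOTf, Et3N, CH2Cl2, 0 °C) would give tert-butyl[(4,6-dimethoxybenzofuran-3-yl)oxy]dimethylsilane F6.
   - Mukaiyama-type addition of F6 to the oxocarbenium ion generated from 4 (TMSOTf cat., CH2Cl2, −78 °C) would give 2-(7-ethoxy-4,5-dimethoxybicyclo[4.2.0]octa-1,3,5-trien-7-yl)-4,6-dimethoxybenzofuran-3(2H)-one F7.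
   - E1cB loss of ethanol (DBU, toluene, 60 °C) would then deliver 8.

Further compounds
F1 | step 4 | 4,5-dimethoxybicyclo[4.2.0]octa-1,3,5-triene-7-carbonitrile (racemic) | COc1ccc2CC(C#N)c2c1OC
F2 | step 4 | 7-(hydroxymethyl)-4,5-dimethoxybicyclo[4.2.0]octa-1,3,5-triene-7-carbonitrile (racemic) | COc1ccc2CC(CO)(C#N)c2c1OC
F3 | step 4 | 7-[(3,5-dimethoxyphenoxy)methyl]-4,5-dimethoxybicyclo[4.2.0]octa-1,3,5-triene-7-carbonitrile (racemic) | COc1cc(OC)cc(OCC2(C#N)Cc3ccc(OC)c(OC)c32)c1
F4 | step 4 | (R)-4,5,5',7'-tetramethoxyspiro[bicyclo[4.2.0]octa-1,3,5-triene-7,3'-chroman]-4'-one (enantiomer of 14) | COc1cc(OC)c2c(c1)OC[C@]1(Cc3ccc(OC)c(OC)c31)C2=O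
F5 | step 3 | (2S,3'S)-4,4'',5'',6-tetramethoxy-3H-dispiro[benzofuran-2,2'-oxirane-3',7''-bicyclo[4.2.0]octa[1,3,5]trien]-3-one (enantiomer of 10) | COc1cc(OC)c2c(c1)O[C@@]3(C2=O)O[C@]34Cc5ccc(OC)c(OC)c54
F6 | step 2 | tert-butyl[(4,6-dimethoxybenzofuran-3-yl)oxy]dimethylsilane | COc1cc(OC)c2c(c1)occ2O[Si](C)(C)C(C)(C)C
F7 | step 2 | 2-(7-ethoxy-4,5-dimethoxybicyclo[4.2.0]octa-1,3,5-trien-7-yl)-4,6-dimethoxybenzofuran-3(2H)-one (mixture of diastereomers) | CCOC1(Cc2ccc(OC)c(OC)c21)C1Oc2cc(OC)cc(OC)c2C1=O
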